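The cycloheptanone is opened at the bond between its ketone carbon (C9) and the ring-fusion CH (C5). This works because C9 stands 1,4 to the cyclopentane carbinol carbon C7. Once C7 is a ketone, C5 is the β-carbon of a cyclopentenone, and C9 can be delivered as a carbene-generated acyl anion. A single intramolecular Stetter reaction then forms C9–C5, closes the seven-membered ring and creates the C5 stereocentre. The precursor is a 4-silyloxy-5,5-dimethylcyclopent-2-enone. Its carbinol carbon C4 carries a four-carbon tether ending in a non-enolisable, α-quaternary aldehyde, with C1, C10 and C4 already configured.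

Key step: step 14

Atom labels used throughout:
- Seven-membered ring: C1 (CHMe), C2, C3, C4 (fusion C–O), C5 (fusion CH), C9 (C=O), C10 (quaternary C).
- Cyclopentane: C4, C5, C6 (CH2), C7 (CHOH), C8 (CMe2).
- Side chain on C10: C11, C12, then the butenolide.
- The target is (1R,4S,5S,7S,10R).

Assumption: at C5 the trans-fused hydroazulenone is taken to be the more stable epimer. The fallback to step 17 covers the opposite case.

Step 1
Reactants: 1 methyl hydrogen (R)-3-methylglutarate
Product: 3 (4R)-4-methyloxan-2-one, via hydroxy ester 2 (not isolated)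
Conditions: BH3·SMe2, THF, 0 °C to rt; aq. work-up; TsOH (cat.), CH2Cl2, rt
Reagents that add atoms: none
Why: Chemoselective borane reduction: BH3 reduces the free acid far faster than the methyl ester and the δ-hydroxy ester then closes to the six-membered lactone under acid catalysis, the stereocentre of 1 (future C1, R) being untouched.

Step 2
Reactants: 3 (4R)-4-methyloxan-2-one; 4 benzyl 2-iodoethyl ether
Product: 6 (3S,4R)-3-[2-(benzyloxy)ethyl]-4-methyloxan-2-one, via lithium enolate 5 (not isolated)
Conditions: LDA, THF, −78 °C; 4, DMPU, −78 to −20 °C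
Reagents that add atoms: none
Why: Enolate alkylation (SN2) of the lactone enolate by a primary iodide in the presence of DMPU should go anti to the C1 methyl group, and the configuration of the new centre is of no consequence because step 3 planarises it again.

Step 3
Reactants: 6 (3S,4R)-3-[2-(benzyloxy)ethyl]-4-methyloxan-2-one
Product: 8 (3R,4R)-3-[2-(benzyloxy)ethyl]-3,4-dimethyloxan-2-one, via lithium enolate 7 (not isolated)
Conditions: LDA, THF, −78 °C; MeI, −78 to −40 °C
Reagents that add atoms: iodomethane, IC
Why: Second enolate alkylation: in enolate 7 allylic 1,2-strain with the C11 chain forces the C1 methyl group pseudoaxial, so the small electrophile attacks the opposite face and sets quaternary C10 (R) with the two methyl groups trans, which is why methyl is introduced last.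

Step 4
Reactants: 8 (3R,4R)-3-[2-(benzyloxy)ethyl]-3,4-dimethyloxan-2-one
Product: 9 (2R,3R)-2-[2-(benzyloxy)ethyl]-2,3-dimethylpentane-1,5-diol
Conditions: LiAlH4, THF, 0 °C to rt
Reagents that add atoms: none
Why: Hydride reduction of a lactone to the 1,5-diol, which leaves the benzyl ether and both stereocentres alone.

Step 5
Reactants: 9 (2R,3R)-2-[2-(benzyloxy)ethyl]-2,3-dimethylpentane-1,5-diol
Product: 10 (2R,3R)-2-[2-(benzyloxy)ethyl]-5-iodo-2,3-dimethylpentan-1-ol
Conditions: I2, PPh3, imidazole, CH2Cl2, 0 °C
Reagents that add atoms: iodine, [I][I]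
Why: Appel-type iodination: iodide can displace the alkoxyphosphonium group only at the unhindered C3 carbinol, because SN2 at the neopentyl C9 carbinol next to quaternary C10 is very slow, and the low temperature disfavours closure to the tetrahydropyran.

Step 6
Reactants: 10 (2R,3R)-2-[2-(benzyloxy)ethyl]-5-iodo-2,3-dimethylpentan-1-ol
Product: 11 TBS ether of 10
Conditions: TBSOTf, 2,6-lutidine, CH2Cl2, 0 °C
Reagents that add atoms: tert-butyldimethylsilyl triflate (TBSOTf), CC(C)(C)[Si](C)(C)OS(=O)(=O)C(F)(F)F
Why: Silylation of the neopentyl alcohol by the reactive triflate and a non-nucleophilic base avoids N-alkylation by the primary iodide, and C9 is masked at the alcohol level because no carbonyl group at C9 would survive the alkyllithium of step 9.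

Step 7
Reactants: 12 2,2-dimethylcyclopentane-1,3-dione
Product: 13 (3R)-3-hydroxy-2,2-dimethylcyclopentan-1-one
Conditions: (S)-1-methyl-3,3-diphenyltetrahydro-1H,3H-pyrrolo[1,2-c][1,3,2]oxazaborole [(S)-Me-CBS] (15 mol %), catecholborane, toluene, −60 °C
Reagents that add atoms: none
Why: Corey–Bakshi–Shibata reduction of one of two homotopic carbonyl groups: the ketone binds with CH2 as the small and CMe2 as the large flank, so the (S)-catalyst should give the (R)-alcohol, and one equivalent of the mild borane at low temperature stops at the ketol.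

Step 8
Reactants: 13 (3R)-3-hydroxy-2,2-dimethylcyclopentan-1-one
Product: 14 (3R)-3-(tert-butyldimethylsilyloxy)-2,2-dimethylcyclopentan-1-one
Conditions: TBSOTf, 2,6-lutidine, CH2Cl2, −78 to 0 °C
Reagents that add atoms: tert-butyldimethylsilyl triflate (TBSOTf), CC(C)(C)[Si](C)(C)OS(=O)(=O)C(F)(F)F
Why: The triflate silylates the hindered secondary alcohol without the strong base that would trigger retro-aldol opening, and hence racemisation, of the β-hydroxy ketone.

Step 9
Reactants: 11 TBS ether of 10; 14 (3R)-3-(tert-butyldimethylsilyloxy)-2,2-dimethylcyclopentan-1-one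
Product: 17 coupled tertiary alcohol (1R,4S,7R,10R; C4–OH cis to C7–OTBS), via alkyllithium 15 (not isolated), via alkylcerium dichloride 16 (not isolated)
Conditions: t-BuLi (2.1 equiv), Et2O–pentane, −78 °C; CeCl3, THF, −78 °C; 14, −78 to −40 °C
Reagents that add atoms: none
Why: Iodine–lithium exchange, transmetalation to the weakly basic organocerium reagent and 1,2-addition to the hindered, enolisable ketone; the OTBS group, pushed pseudoaxial by the adjacent CMe2 group, screens its own face, so C3 should enter anti to it and set C4 (S), a minor epimer being removable by chromatography (C7 is only a relay and is erased in step 11, so either enantiomer of 14 can be chosen to match the observed facial preference).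

Step 10
Reactants: 17 coupled tertiary alcohol
Product: 18 triol (1R,4S,7R,10R)
Conditions: TBAF, THF, rt to 50 °C
Reagents that add atoms: none
Why: Fluoride cleaves both TBS ethers while the benzyl ether is inert, so the differentiation of C12–O from C7–O and C9–O does not rest on rate differences between silyl groups.

Step 11
Reactants: 18 triol
Product: 19 β-hydroxy keto aldehyde (1R,4S,10R)
Conditions: Dess–Martin periodinane, CH2Cl2, rt
Reagents that add atoms: none
Why: Dess–Martin oxidation takes the primary C9 alcohol to the aldehyde and the secondary C7 alcohol to the ketone in one operation under nearly neutral conditions, the tertiary C4 alcohol being unoxidisable.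

Step 12
Reactants: 19 β-hydroxy keto aldehyde
Product: 20 C4 trimethylsilyl ether and C6=C7 trimethylsilyl enol ether of 19
Conditions: TMSOTf, Et3N, CH2Cl2, −78 to 0 °C
Reagents that add atoms: trimethylsilyl triflate (TMSOTf), C[Si](C)(C)OS(=O)(=O)C(F)(F)F
Why: Soft enolisation and O-silylation: the tertiary alcohol is capped and the C7 ketone gives the only possible enol ether (towards C6, since C8 is quaternary), while the aldehyde has no α-hydrogen.

Step 13
Reactants: 20 bis-silylated aldehyde
Product: 21 Stetter precursor (1R,4S,10R): 4-(trimethylsilyloxy)-5,5-dimethylcyclopent-2-enone tethered to the α-quaternary aldehyde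
Conditions: Pd(OAc)2 (1.05 equiv), MeCN, rt
Reagents that add atoms: none
Why: Saegusa–Ito oxidation: palladation of the silyl enol ether at C6 and β-hydride elimination from C5 give the enone, with the tertiary silyl ether, the aldehyde and the benzyl ether as spectators.

Step 14
Reactants: 21 Stetter precursor
Product: 23 trans-fused bicyclic 1,4-diketone (1R,4S,5S,10R), via cis-fused diketone 22 (not isolated)
Conditions: 2-(pentafluorophenyl)-6,7-dihydro-5H-pyrrolo[2,1-c][1,2,4]triazol-2-ium tetrafluoroborate (30 mol %), i-Pr2NEt (30 mol %), toluene (0.01 M), 80 °C; then DBU, 60 °C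
Reagents that add atoms: none
Why: Base frees the triazolylidene, which attacks the C9 formyl group; a formal 1,2-hydrogen shift gives the enaminol (Breslow intermediate) in which C9 is nucleophilic, its conjugate addition to C5 forms the C9–C5 bond, and proton transfer to C6 with expulsion of the carbene releases the 1,4-diketone, i.e. an intramolecular Stetter reaction of an aliphatic aldehyde with a cyclic enone. The cycloheptanone closes in the 7-exo-trig mode (C6 remains outside the new ring), a ring size with few examples for this reaction, hence the high dilution, the heat and the small, electron-poor N-C6F5 carbene that eases enaminol formation from a crowded aldehyde. The selectivity needed is reaction of the acyl anion with C5 only, and 21 secures it: C10 is quaternary, so the aldehyde can neither enolise nor aldolise and is too hindered for intermolecular benzoin coupling, while the enone, flanked by C8 (CMe2) and fully substituted C4, has no acidic hydrogen and is left with the acceptor role alone. The tether leaves C4 on the face opposite to OSiMe3 and can span only that face of the flat enone, so the kinetic product should be the cis-fused diketone 22. C5–H is the only enolisable hydrogen next to C9, so DBU equilibrates this centre alone; the trans-fused epimer 23 (C9 cis to the C4 oxygen, 5S) is expected to prevail, as in the parent perhydroazulen-4-ones, and C1, C4 and C10 cannot epimerise.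

Step 15
Reactants: 23 trans-fused bicyclic 1,4-diketone
Product: 25 trans-fused hydroxy diketone with free C4–OH and C12–OH, via primary alcohol 24 (not isolated)
Conditions: H2 (1 atm), Pd/C, EtOAc, rt; filter; 1 M HCl, THF, 0 °C
Reagents that add atoms: none
Why: Hydrogenolysis of the benzyl ether (no alkene is left in the molecule) followed by mild acid hydrolysis of the tertiary trimethylsilyl ether, conditions that affect neither the ketones nor C5.

Step 16
Reactants: 25 trans-fused hydroxy diketone
Product: 26 C12 iodide of 25
Conditions: I2, PPh3, imidazole, CH2Cl2, 0 °C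
Reagents that add atoms: iodine, [I][I]
Why: Appel-type iodination of the only primary alcohol, the tertiary C4 alcohol being inert; the step follows all base treatment because a γ-iodo ketone would not tolerate enolising conditions.

Step 17
Reactants: 26 iodo hydroxy diketone
Product: 27 iodo diol (1R,4S,5S,7S,10R)
Conditions: Me4NBH(OAc)3, MeCN–AcOH (1:1), −20 °C to rt
Reagents that add atoms: none
Why: Evans–Saksena reduction: acetate exchange at C4–OH gives an alkoxydiacetoxyborohydride that hands its hydride to C7 on the face carrying C4–OH, so the new hydroxyl ends trans to it (7S), while the unbound reagent does not reduce ketones, C9 between quaternary C10 and the fusion CH is far more hindered than C7, and the alkyl iodide is inert.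

Step 18
Reactants: 27 iodo diol; 28 4-bromofuran-2(5H)-one
Product: 29 target CNP0077405.3
Conditions: NiBr2(dme) (10 mol %), 4,4'-di-tert-butyl-2,2'-bipyridine (10 mol %), Zn, DMA, rt
Reagents that add atoms: none
Why: Nickel-catalysed cross-electrophile (reductive) coupling of a primary alkyl iodide with an alkenyl bromide: the bromofuranone adds to low-valent nickel, the alkyl radical from the iodide is captured and reductive elimination forms the bond from C12 to the butenolide β-carbon under neutral conditions that tolerate hydroxyl groups, ketone and lactone and touch no stereocentre.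

Compound list
1 | methyl hydrogen (R)-3-methylglutarate, (3R)-5-methoxy-3-methyl-5-oxopentanoic acid | COC(=O)C[C@H](C)CC(=O)O | starting material
2 | methyl (3R)-5-hydroxy-3-methylpentanoate | COC(=O)C[C@H](C)CCO | intermediate
3 | (4R)-4-methyloxan-2-one | C[C@@H]1CCOC(=O)C1 | intermediate
4 | benzyl 2-iodoethyl ether | ICCOCc1ccccc1 | starting material
5 | lithium enolate of 3 | C[C@@H]1CCOC(O[Li])=C1 | intermediate
6 | (3S,4R)-3-[2-(benzyloxy)ethyl]-4-methyloxan-2-one (substituents trans) | C[C@@H]1CCOC(=O)[C@H]1CCOCc1ccccc1 | intermediate
7 | lithium enolate of 6 | C[C@@H]1CCOC(O[Li])=C1CCOCc1ccccc1 | intermediate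
8 | (3R,4R)-3-[2-(benzyloxy)ethyl]-3,4-dimethyloxan-2-one (methyl groups trans) | C[C@@H]1CCOC(=O)[C@]1(C)CCOCc1ccccc1 | intermediate
9 | (2R,3R)-2-[2-(benzyloxy)ethyl]-2,3-dimethylpentane-1,5-diol | OC[C@](C)(CCOCc1ccccc1)[C@H](C)CCO | intermediate
10 | (2R,3R)-2-[2-(benzyloxy)ethyl]-5-iodo-2,3-dimethylpentan-1-ol | OC[C@](C)(CCOCc1ccccc1)[C@H](C)CCI | intermediate
11 | tert-butyldimethylsilyl ether of 10 (C9–OTBS, C3–I, 1R,10R) | CC(C)(C)[Si](C)(C)OC[C@](C)(CCOCc1ccccc1)[C@H](C)CCI | intermediate
12 | 2,2-dimethylcyclopentane-1,3-dione | CC1(C)C(=O)CCC1=O | starting material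
13 | (3R)-3-hydroxy-2,2-dimethylcyclopentan-1-one | O=C1CC[C@@H](O)C1(C)C | intermediate
14 | (3R)-3-(tert-butyldimethylsilyloxy)-2,2-dimethylcyclopentan-1-one | O=C1CC[C@@H](O[Si](C)(C)C(C)(C)C)C1(C)C | intermediate
15 | primary alkyllithium from 11 (Li on C3) | CC(C)(C)[Si](C)(C)OC[C@](C)(CCOCc1ccccc1)[C@H](C)CC[Li] | intermediate
16 | alkylcerium dichloride from 15 (CeCl2 on C3) | CC(C)(C)[Si](C)(C)OC[C@](C)(CCOCc1ccccc1)[C@H](C)CC[Ce](Cl)Cl | intermediate
17 | coupled tertiary alcohol (1R,4S,7R,10R): 3-(TBSO)-2,2-dimethylcyclopentan-1-ol whose carbinol carbon C4 bears the chain C3H2–C2H2–C1H(CH3)–C10(CH3)(CH2OTBS)(CH2CH2OBn); C4–OH cis to C7–OTBS | CC(C)(C)[Si](C)(C)OC[C@](C)(CCOCc1ccccc1)[C@H](C)CC[C@]1(O)CC[C@@H](O[Si](C)(C)C(C)(C)C)C1(C)C | intermediate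
18 | triol (1R,4S,7R,10R): 17 with C7–OH and C9–OH free | OC[C@](C)(CCOCc1ccccc1)[C@H](C)CC[C@]1(O)CC[C@@H](O)C1(C)C | intermediate
19 | β-hydroxy keto aldehyde (1R,4S,10R): C7 ketone, C9 aldehyde, free C4–OH | O=C[C@](C)(CCOCc1ccccc1)[C@H](C)CC[C@]1(O)CCC(=O)C1(C)C | intermediate
20 | bis-silylated aldehyde: C4–OSiMe3 and C6=C7 trimethylsilyl enol ether | O=C[C@](C)(CCOCc1ccccc1)[C@H](C)CC[C@]1(O[Si](C)(C)C)CC=C(O[Si](C)(C)C)C1(C)C | intermediate
21 | Stetter precursor (1R,4S,10R): 4-(trimethylsilyloxy)-5,5-dimethylcyclopent-2-enone tethered through C3–C2–C1 to C10, which bears CH3, CH2CH2OBn and CHO | O=C[C@](C)(CCOCc1ccccc1)[C@H](C)CC[C@]1(O[Si](C)(C)C)C=CC(=O)C1(C)C | intermediate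
22 | cis-fused bicyclic 1,4-diketone (1R,4S,5R,10R): C9 trans to C4–OSiMe3 | C[C@@H]1CC[C@]2(O[Si](C)(C)C)[C@@H](CC(=O)C2(C)C)C(=O)[C@]1(C)CCOCc1ccccc1 | intermediate
23 | trans-fused bicyclic 1,4-diketone (1R,4S,5S,10R): C9 cis to C4–OSiMe3 | C[C@@H]1CC[C@]2(O[Si](C)(C)C)[C@H](CC(=O)C2(C)C)C(=O)[C@]1(C)CCOCc1ccccc1 | intermediate
24 | debenzylated 23 (C12–OH free, C4–OSiMe3) | C[C@@H]1CC[C@]2(O[Si](C)(C)C)[C@H](CC(=O)C2(C)C)C(=O)[C@]1(C)CCO | intermediate
25 | trans-fused hydroxy diketone (C4–OH and C12–OH free) | C[C@@H]1CC[C@]2(O)[C@H](CC(=O)C2(C)C)C(=O)[C@]1(C)CCO | intermediate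
26 | C12 iodide of 25 | C[C@@H]1CC[C@]2(O)[C@H](CC(=O)C2(C)C)C(=O)[C@]1(C)CCI | intermediate
27 | iodo diol (1R,4S,5S,7S,10R): C7–OH trans to C4–OH | C[C@@H]1CC[C@]2(O)[C@H](C[C@H](O)C2(C)C)C(=O)[C@]1(C)CCI | intermediate
28 | 4-bromofuran-2(5H)-one | O=C1C=C(Br)CO1 | starting material
29 | target CNP0077405.3 (1R,4S,5S,7S,10R) | C[C@@H]1CC[C@]2(O)[C@H](C[C@H](O)C2(C)C)C(=O)[C@]1(C)CCC1=CC(=O)OC1 | target

Total step count: 18. Longest linear sequence: 16 steps (steps 1–6 and 9–18).

Steps most likely to fail

Step 14
- What may go wrong: the carbene may add slowly to the neopentyl-type aldehyde. Closure of a seven-membered ring onto a β-carbon next to fully substituted C4 may also be slow, so that catalyst decay outruns cyclisation.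
- Fallback (reductive radical closure of the same bond, then re-oxidation): it sets out from 21.
- SmI2 in THF with t-BuOH (−78 to 0 °C) turns the aldehyde into its ketyl radical. This adds 7-exo to the same enone β-carbon in a ketyl–olefin cyclisation, a process less sensitive to crowding than addition of the bulky enaminol. The product is the cis-fused C9 carbinol F1, whose configuration at C9 is irrelevant.
- Dess–Martin oxidation of F1 gives 22.
- DBU, as in the second stage of step 14, converts 22 into 23.

Step 17
- What may go wrong: in the trans-fused series C9 stands cis to the C4 hydroxyl group, so the boron-bound hydride may be handed to C9 as well as to C7.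
- Slow acetate exchange at the crowded tertiary alcohol may also let undirected attack from the wrong face compete.
- An unfavourable position of the C5 equilibrium at the silyl ether stage would hurt at the same point.
- Fallback (reduction before epimerisation): step 14 is stopped before DBU is added and 22 is isolated.
- Hydrogenolysis gives the cis-fused silyl ether alcohol F2, and dilute acid gives the cis-fused hydroxy diketone F3.
- In F3 the seven-membered ring hangs from the face opposite to C4–OH. C9 is therefore out of reach of the bound hydride, and the convex face coincides with the directing face. Me4NBH(OAc)3 should then give the cis-fused triol F4 (7S).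
- DBU in toluene then equilibrates C5 and leads to the trans-fused triol F5. The equilibrium is now helped by the hydrogen bond between C4–OH and the C9 carbonyl group, which only the trans-fused epimer can form.
- PPh3/I2/imidazole iodinates the only primary alcohol of F5, which brings the sequence back to 27.

Step 18
- What may go wrong: the primary C12 radical may be lost to 1,5-hydrogen transfer from C5–H, to reduction or to dimerisation before nickel captures it. Direct reduction or homocoupling of the bromofuranone by zinc is also possible.
- Fallback (preformed organozinc and palladium catalysis instead of radical capture): it sets out from 27.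
- TMSOTf/2,6-lutidine gives the bis(trimethylsilyl) ether F6.
- Zinc dust with LiCl in THF inserts into the C–I bond to give the alkylzinc iodide F7.
- Negishi coupling of F7 with 28 under Pd(PPh3)4 gives the silylated butenolide F8.
- Dilute HCl in THF removes both silyl groups and gives 29.

Further compounds
F1 | step 14 | cis-fused C9 carbinol (C9–OH in place of the C9 ketone of 22, C9 configuration not assigned) | C[C@@H]1CC[C@]2(O[Si](C)(C)C)[C@@H](CC(=O)C2(C)C)C(O)[C@]1(C)CCOCc1ccccc1
F2 | step 17 | cis-fused silyl ether alcohol (debenzylated 22) | C[C@@H]1CC[C@]2(O[Si](C)(C)C)[C@@H](CC(=O)C2(C)C)C(=O)[C@]1(C)CCO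
F3 | step 17 | cis-fused hydroxy diketone (C5 epimer of 25) | C[C@@H]1CC[C@]2(O)[C@@H](CC(=O)C2(C)C)C(=O)[C@]1(C)CCO
F4 | step 17 | cis-fused triol (1R,4S,5R,7S,10R) | C[C@@H]1CC[C@]2(O)[C@@H](C[C@H](O)C2(C)C)C(=O)[C@]1(C)CCO
F5 | step 17 | trans-fused triol (1R,4S,5S,7S,10R) | C[C@@H]1CC[C@]2(O)[C@H](C[C@H](O)C2(C)C)C(=O)[C@]1(C)CCO
F6 | step 18 | bis(trimethylsilyl) ether of 27 | C[C@@H]1CC[C@]2(O[Si](C)(C)C)[C@H](C[C@H](O[Si](C)(C)C)C2(C)C)C(=O)[C@]1(C)CCI
F7 | step 18 | alkylzinc iodide from F6 | C[C@@H]1CC[C@]2(O[Si](C)(C)C)[C@H](C[C@H](O[Si](C)(C)C)C2(C)C)C(=O)[C@]1(C)CC[Zn]I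
F8 | step 18 | bis(trimethylsilyl) ether of 29 | C[C@@H]1CC[C@]2(O[Si](C)(C)C)[C@H](C[C@H](O[Si](C)(C)C)C2(C)C)C(=O)[C@]1(C)CCC1=CC(=O)OC1
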